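**Abbreviations:** TIPS = triisopropylsilyl; TBS = tert-butyldimethylsilyl; geranyl = (2E)-3,7-dimethylocta-2,6-dien-1-yl; Rh2(PTTL)4 = dirhodium tetrakis(N-phthaloyl-tert-leucinate). Flavanone numbering (O1, C2–C4, C4a, C5–C8, C8a) is used for all ring positions.

## The problem

Schizolaenone C (13) is a (2S)-flavanone: a dihydropyranone ring C fused to a phloroglucinol-type ring A, with a 3,5-dihydroxyphenyl ring B on C2 and an (E)-geranyl chain on C6 between the C5 and C7 hydroxyls. C2 is the only stereocentre, so nothing in the molecule can relay its configuration; it must come from a reagent or a catalyst. Once set, C2 is fragile: it is a benzylic ether carbon β to the C4 ketone, and base opens ring C to the 2'-hydroxychalcone, which recloses as the racemate. The geranyl chain forbids hydrogenolysis, strong Lewis acids and strong protic acid (its alkenes cyclise onto the flanking phenols), and its C2''=C3'' double bond has to arrive with the E geometry intact. Ring A poses a regiochemical question: of its three oxygens, the one that becomes O1 must be the one that does not flank the geranyl carbon, or the 8-geranyl isomer results. The feature that allows a short solution is C2 itself: it is a benzylic carbon bound to O1 and lies six atoms from C3 along C4, C4a, C8a and O1. The C2–C3 bond can therefore be made by insertion of a C3 carbenoid into the methylene C–H of an aryl benzyl ether, which closes ring C and creates C2 in one operation.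

## Retrosynthesis

**13 from 12 (four O–Si bonds).** The phenols are masked as silyl ethers because these come off with buffered fluoride, without base, hydrogen or strong acid, so C2 and the chain are safe. Silicon also puts no C–H on the atom next to the C5 oxygen; an acetal there would offer the carbenoid a second six-membered insertion. TIPS is chosen over smaller silyl groups so that the ethers para and ortho to the carbonyl survive the enolate and amine steps. The forward step asks only for complete cleavage of the flanked C5 ether.

**12 from 11 (C2–C3).** Cutting O1–C2 would lead to a chalcone and a reversible, base-mediated oxa-Michael closure, which threatens C2 and leaves open which ortho oxygen closes. Cutting C4–C4a would need an acid-mediated acylation next to the chain. Cutting C2–C3 turns the stereocentre into a pair of enantiotopic hydrogens: 11 has no ring C and no stereocentre, and O1 is already fixed as an ether, so the 6- versus 8-geranyl question is settled before ring closure. The forward reaction must select one benzylic hydrogen and must prefer C–H insertion to ylide formation at O1.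

**11 from 9 (C3=N2).** The diazo group is put on the methyl ketone by detrifluoroacetylative diazo transfer. This avoids a benzoic acid, an acid chloride and diazomethane, and uses only a hindered amide base and an amine. The precursor 9 is an ordinary acetophenone.

**9 from 8, and 8 from 4 and 7 (one O–Si bond, then the O1–CH2 bond).** The last silyl group goes on the hindered, chelated C5 hydroxyl of 8. The benzyl ether is made by Mitsunobu coupling of 4 with alcohol 7 rather than with a bromide and carbonate, because aryl silyl ethers conjugated to a carbonyl are labile to carbonate in polar media. In 4 the hydroxyl between acetyl and geranyl is shielded and held in the stronger hydrogen bond, so the reaction is asked to alkylate only the other ortho hydroxyl.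

**4 from 3, and 3 from 1 and 2 (one O–Si bond, then C6–C1'').** The chain is attached by direct C-alkylation of the symmetric acetophenone 1 with bromide 2, a known one-step preparation of 3 that displaces bromide at the primary carbon and leaves the E alkene alone. A para-Claisen–Cope relay of an O-geranyl ether would fix the position of the chain, but it passes through a tertiary linalyl-type centre and re-forms the C2''=C3'' alkene without geometric control; it is set aside for that reason. The price of the direct route is that the three hydroxyls of 3 must be told apart; the first call is one equivalent of silyl chloride at the most acidic, para hydroxyl.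

**7 from 6, and 6 from 5 (C–H at the benzylic carbon; two O–Si bonds).** Ring B comes from 3,5-dihydroxybenzaldehyde (5). Silylating the aldehyde and then reducing it avoids the phenol-versus-alcohol selectivity problem of silylating 3,5-dihydroxybenzyl alcohol directly.

## Roads not taken

**Alternative 1:** The cut runs through ring A (C4a–C5 last), so that ring A is grown on a finished, enantioenriched ring C. Heating the dioxinone A2 expels acetone; the acylketene is attacked by C4a, the α-carbon of the vinylogous ester, and the cyclohexadienone tautomerises to the resorcinol A1.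
- Merits: C2 would come from a catalytic asymmetric hetero-Diels–Alder reaction when the pyranone core of A2 is made, a more dependable source of enantiopurity than selection between two enantiotopic hydrogens. The place of the chain and the identity of O1 are fixed by construction. In both respects this road is better than the chosen one, and the C5 and C7 hydroxyls emerge free.
- Weak points: A2 is long to make (a geranylated dioxinone joined through C8 to the pyranone). C4a is a weak nucleophile, so the closure needs prolonged heating, under which the benzylic C2–O1 bond β to the carbonyl can open and reclose, and the acylketene can dimerise or acylate oxygen. The ring B acetals of A1 must be removed by acid beside a geranyl chain with free flanking phenols.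
- Comparison: the chosen plan sets against the better-secured stereocentre a much shorter linear sequence, ring closure at or below room temperature under neutral conditions, and a fluoride-only deprotection.

**Alternative 2:** The cut is C3–C4, made as an enol ether double bond. Second-generation Grubbs catalyst joins the vinyl group on C2 of A4 with the silyl enol ether methylene on C4, ethylene leaves, and the 4-silyloxy-2H-chromene A3 forms; hydrolysis gives the ketone.
- Merits: the stereocentre is made earlier, in the C–O bond formation that gives A4 (enantioselective allylic etherification), which has broader precedent than carbenoid insertion. Metathesis is neutral and does not touch C2.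
- Weak points: A4 carries two more alkenes in the geranyl chain, and the 1,1-disubstituted, doubly flanked enol ether is a slow partner, so the ruthenium carbene has time to engage the chain. A4 is an aryl ether of an allylic and benzylic carbinol with a free ortho position at C8, so aromatic Claisen rearrangement and ionisation threaten C2 on warming. Four acetals must be cleaved by acid at the end.
- Comparison: this road is as good or better for the origin of the stereocentre and about as long. The chosen plan offers no alkene-selective catalyst near the chain, no thermally labile allyl aryl ether and no acid step.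

**Alternative 3:** The cut is O1–C8a. Pd(OAc)2, a bulky di-tert-butyl biaryl phosphine and Cs2CO3 couple the C2 hydroxyl of the diol triflate A6 with C8a, with retention at C2, to give the flavan-4-ol A5; oxidation at C4 and acetal removal follow.
- Merits: the C–O coupling does not touch C2, so a configuration set by standard asymmetric aldol or reduction chemistry is carried through unchanged. This is better than having to choose between enantiotopic hydrogens.
- Weak points: C4 must be carried as a carbinol and oxidised afterwards. The palladium alkoxide of a secondary benzylic alcohol can undergo β-hydride elimination. The electron-rich triflate is slow in oxidative addition and open to S–O cleavage by carbonate. The end game again needs acid next to the chain.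
- Comparison: more steps and a more delicate finish. The chosen plan forms ring C directly at the ketone oxidation level and removes all protecting groups with fluoride.

Key step: step 8

**Assumption:** The enantiomer of Rh2(PTTL)4 is chosen so as to deliver the (2S)-chromanone. The sense of induction for this substrate class would be confirmed on the first batch.

## Route

Step 1
Reactants: 1 2,4,6-trihydroxyacetophenone; 2 geranyl bromide
Product: 3 1-(3-geranyl-2,4,6-trihydroxyphenyl)ethanone
Conditions: K2CO3, acetone, reflux
Reagents that add atoms: none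
Why: C-alkylation of the ambident phloroglucinol phenoxide (a vinylogous triketone enolate) by a primary allylic bromide, the known one-step entry to this acetophenone; SN2 displacement leaves the E alkene untouched, and one equivalent of 2 keeps O-alkylation and double alkylation as separable side paths.

Step 2
Reactants: 3 1-(3-geranyl-2,4,6-trihydroxyphenyl)ethanone
Product: 4 1-[3-geranyl-2,6-dihydroxy-4-(triisopropylsilyloxy)phenyl]ethanone
Conditions: TIPSCl (1.05 equiv), imidazole, DMF, 0 °C
Reagents that add atoms: triisopropylsilyl chloride, CC(C)[Si](Cl)(C(C)C)C(C)C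
Why: Chemoselective phenol silylation: the hydroxyl para to the acetyl group is the most acidic and never chelates the carbonyl, so one equivalent of the bulky chloride should go there first, as in the selective 7-O-protection of 5,7-dihydroxyflavonoids; any bis-silyl ether is separable.

Step 3
Reactants: 5 3,5-dihydroxybenzaldehyde
Product: 6 3,5-bis(triisopropylsilyloxy)benzaldehyde
Conditions: TIPSCl, imidazole, DMF, rt
Reagents that add atoms: triisopropylsilyl chloride, CC(C)[Si](Cl)(C(C)C)C(C)C
Why: Standard silylation of two unhindered phenols; the aldehyde is inert.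

Step 4
Reactants: 6 3,5-bis(triisopropylsilyloxy)benzaldehyde
Product: 7 [3,5-bis(triisopropylsilyloxy)phenyl]methanol
Conditions: NaBH4, MeOH–THF, 0 °C
Reagents that add atoms: none
Why: Borohydride reduction of an aromatic aldehyde; aryl TIPS ethers tolerate cold methanolic borohydride.

Step 5
Reactants: 4 1-[3-geranyl-2,6-dihydroxy-4-(triisopropylsilyloxy)phenyl]ethanone; 7 [3,5-bis(triisopropylsilyloxy)phenyl]methanol
Product: 8 1-[2-{[3,5-bis(triisopropylsilyloxy)phenyl]methoxy}-5-geranyl-6-hydroxy-4-(triisopropylsilyloxy)phenyl]ethanone
Conditions: PPh3, DIAD, THF, 0 °C → rt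
Reagents that add atoms: none
Why: Mitsunobu etherification of a phenol with a primary benzylic alcohol under neutral conditions, so no silyl ether is lost; the hydroxyl between acetyl and geranyl is shielded and held in the stronger chelate, so the unflanked ortho hydroxyl (the future O1) should react, and the remaining chelated hydroxyl stops a second alkylation.

Step 6
Reactants: 8 1-[2-{[3,5-bis(triisopropylsilyloxy)phenyl]methoxy}-5-geranyl-6-hydroxy-4-(triisopropylsilyloxy)phenyl]ethanone
Product: 9 1-[2-{[3,5-bis(triisopropylsilyloxy)phenyl]methoxy}-5-geranyl-4,6-bis(triisopropylsilyloxy)phenyl]ethanone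
Conditions: TIPSOTf, 2,6-lutidine, CH2Cl2, −78 → 0 °C
Reagents that add atoms: triisopropylsilyl trifluoromethanesulfonate, CC(C)[Si](OS(=O)(=O)C(F)(F)F)(C(C)C)C(C)C
Why: Silylation of a hindered, hydrogen-bonded phenol needs the silyl triflate; with 2,6-lutidine at low temperature O–H silylation should outrun enol ether formation at the twisted methyl ketone.

Step 7
Reactants: 9 1-[2-{[3,5-bis(triisopropylsilyloxy)phenyl]methoxy}-5-geranyl-4,6-bis(triisopropylsilyloxy)phenyl]ethanone
Product: 11 2-diazo-1-[2-{[3,5-bis(triisopropylsilyloxy)phenyl]methoxy}-5-geranyl-4,6-bis(triisopropylsilyloxy)phenyl]ethanone, via trifluoroacetyl diketone 10 (not isolated)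
Conditions: LiHMDS, THF, −78 °C; CF3CO2CH2CF3; aq. HCl (5%) work-up, crude carried on; MsN3, Et3N, H2O, MeCN, rt
Reagents that add atoms: methanesulfonyl azide, CS(=O)(=O)N=[N+]=[N-]; 2,2,2-trifluoroethyl trifluoroacetate, O=C(OCC(F)(F)F)C(F)(F)F (its atoms are held only in 10)
Why: Detrifluoroacetylative diazo transfer (a Regitz-type transfer with an activating acyl group): the lithium enolate of the methyl ketone is C-acylated, the activated 1,3-diketone takes the diazo group from the sulfonyl azide, and the trifluoroacetyl group leaves as the N-acyl sulfonamide; the conditions spare silyl ethers and alkenes.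

Step 8
Reactants: 11 2-diazo-1-[2-{[3,5-bis(triisopropylsilyloxy)phenyl]methoxy}-5-geranyl-4,6-bis(triisopropylsilyloxy)phenyl]ethanone
Product: 12 (2S)-2-[3,5-bis(triisopropylsilyloxy)phenyl]-6-geranyl-5,7-bis(triisopropylsilyloxy)chroman-4-one
Conditions: Rh2(PTTL)4 (2 mol %, enantiomer giving the (2S)-ketone), 4 Å MS, hexane–CH2Cl2, 0 °C, slow addition of 11
Reagents that add atoms: none
Why: Loss of nitrogen from 11 on the divalent rhodium carboxylate gives an electrophilic acceptor carbenoid at C3, which inserts into one benzylic C–H of the O1–CH2 group through a three-centre, hydride-transfer-like transition state and so forms C2–C3. The closest known reaction type is the enantioselective intramolecular C–H insertion of ortho-alkoxyaryl diazoketones to 2-substituted chroman-4-ones under chiral dirhodium tetracarboxylates. Ring C closes as a six-membered ring by 1,6-insertion (carbenoid carbon and C–H carbon linked through C4, C4a, C8a and O1), the only ring size this tether allows. C2 is set by catalyst control: the phthalimido walls of the tert-leucinate ligands should let only one of the two enantiotopic benzylic hydrogens reach the carbenoid. The step needs chemoselectivity for C–H insertion over oxonium ylide formation at O1 with 1,2-benzyl shift, over addition to the C2''=C3'' alkene and over O–H insertion. The substrate secures this because the target C–H is activated by both O1 and the aryl ring, the silyl ethers carry no C–H on the atom next to oxygen and leave no free hydroxyl, the alkene can only be reached through a seven-membered ring, and the two ortho substituents twist the acyl group out of the arene plane, which hampers the planar five-membered ylide. A weakly polar, non-coordinating medium and slow addition further disfavour the zwitterionic ylide and carbene dimerisation.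

Step 9
Reactants: 12 (2S)-2-[3,5-bis(triisopropylsilyloxy)phenyl]-6-geranyl-5,7-bis(triisopropylsilyloxy)chroman-4-one
Product: 13 schizolaenone C, (2S)-2-(3,5-dihydroxyphenyl)-6-geranyl-5,7-dihydroxychroman-4-one
Conditions: HF·pyridine, pyridine, THF, 0 °C → rt
Reagents that add atoms: none
Why: Fluoride-driven cleavage of four aryl silyl ethers in a pyridine-buffered, non-basic medium: no phenoxide or enolate builds up, so ring C should not open and C2 should keep its configuration, and the medium is too weakly acidic to cyclise the chain onto the freed phenols.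

## Compound list

1 | 2,4,6-trihydroxyacetophenone | CC(=O)c1c(O)cc(O)cc1O | starting material
2 | geranyl bromide, (2E)-1-bromo-3,7-dimethylocta-2,6-diene | CC(C)=CCC/C(C)=C/CBr | starting material
3 | 1-(3-geranyl-2,4,6-trihydroxyphenyl)ethanone | CC(=O)c1c(O)cc(O)c(C/C=C(\C)CCC=C(C)C)c1O | intermediate
4 | 1-[3-geranyl-2,6-dihydroxy-4-(triisopropylsilyloxy)phenyl]ethanone | CC(=O)c1c(O)cc(O[Si](C(C)C)(C(C)C)C(C)C)c(C/C=C(\C)CCC=C(C)C)c1O | intermediate
5 | 3,5-dihydroxybenzaldehyde | O=Cc1cc(O)cc(O)c1 | starting material
6 | 3,5-bis(triisopropylsilyloxy)benzaldehyde | O=Cc1cc(O[Si](C(C)C)(C(C)C)C(C)C)cc(O[Si](C(C)C)(C(C)C)C(C)C)c1 | intermediate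
7 | [3,5-bis(triisopropylsilyloxy)phenyl]methanol | OCc1cc(O[Si](C(C)C)(C(C)C)C(C)C)cc(O[Si](C(C)C)(C(C)C)C(C)C)c1 | intermediate
8 | 1-[2-{[3,5-bis(triisopropylsilyloxy)phenyl]methoxy}-5-geranyl-6-hydroxy-4-(triisopropylsilyloxy)phenyl]ethanone | CC(=O)c1c(OCc2cc(O[Si](C(C)C)(C(C)C)C(C)C)cc(O[Si](C(C)C)(C(C)C)C(C)C)c2)cc(O[Si](C(C)C)(C(C)C)C(C)C)c(C/C=C(\C)CCC=C(C)C)c1O | intermediate
9 | 1-[2-{[3,5-bis(triisopropylsilyloxy)phenyl]methoxy}-5-geranyl-4,6-bis(triisopropylsilyloxy)phenyl]ethanone | CC(=O)c1c(OCc2cc(O[Si](C(C)C)(C(C)C)C(C)C)cc(O[Si](C(C)C)(C(C)C)C(C)C)c2)cc(O[Si](C(C)C)(C(C)C)C(C)C)c(C/C=C(\C)CCC=C(C)C)c1O[Si](C(C)C)(C(C)C)C(C)C | intermediate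
10 | 1-[2-{[3,5-bis(triisopropylsilyloxy)phenyl]methoxy}-5-geranyl-4,6-bis(triisopropylsilyloxy)phenyl]-4,4,4-trifluorobutane-1,3-dione | FC(F)(F)C(=O)CC(=O)c1c(OCc2cc(O[Si](C(C)C)(C(C)C)C(C)C)cc(O[Si](C(C)C)(C(C)C)C(C)C)c2)cc(O[Si](C(C)C)(C(C)C)C(C)C)c(C/C=C(\C)CCC=C(C)C)c1O[Si](C(C)C)(C(C)C)C(C)C | intermediate
11 | 2-diazo-1-[2-{[3,5-bis(triisopropylsilyloxy)phenyl]methoxy}-5-geranyl-4,6-bis(triisopropylsilyloxy)phenyl]ethanone | [N-]=[N+]=CC(=O)c1c(OCc2cc(O[Si](C(C)C)(C(C)C)C(C)C)cc(O[Si](C(C)C)(C(C)C)C(C)C)c2)cc(O[Si](C(C)C)(C(C)C)C(C)C)c(C/C=C(\C)CCC=C(C)C)c1O[Si](C(C)C)(C(C)C)C(C)C | intermediate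
12 | (2S)-2-[3,5-bis(triisopropylsilyloxy)phenyl]-6-geranyl-5,7-bis(triisopropylsilyloxy)chroman-4-one | CC(C)=CCC/C(C)=C/Cc1c(O[Si](C(C)C)(C(C)C)C(C)C)cc2c(c1O[Si](C(C)C)(C(C)C)C(C)C)C(=O)C[C@@H](c1cc(O[Si](C(C)C)(C(C)C)C(C)C)cc(O[Si](C(C)C)(C(C)C)C(C)C)c1)O2 | intermediate
13 | schizolaenone C, (2S)-2-(3,5-dihydroxyphenyl)-6-geranyl-5,7-dihydroxychroman-4-one | CC(C)=CCC/C(C)=C/Cc1c(O)cc2c(c1O)C(=O)C[C@@H](c1cc(O)cc(O)c1)O2 | target

## Step count and risks

Total: 9 steps. Longest linear sequence: 7 steps (steps 1, 2, 5, 6, 7, 8, 9 from 1; equally steps 3–9 from 5).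

**Step 8 (key step).** Most likely to go wrong: the unsubstituted acceptor carbenoid is very reactive and its transition state is early, so discrimination between the two enantiotopic benzylic hydrogens may be poor; some material may also leak through the oxonium ylide. Fallback, from 11 back to 12: give up catalyst-controlled induction and resolve. Decomposition of 11 with achiral Rh2(OAc)4 in CH2Cl2 should give the racemic 2-[3,5-bis(triisopropylsilyloxy)phenyl]-6-geranyl-5,7-bis(triisopropylsilyloxy)chroman-4-one F1. Asymmetric transfer hydrogenation of F1 with RuCl(p-cymene)[(R,R)-TsDPEN] and HCO2H–Et3N is a known kinetic resolution of flavanones. Hydride is delivered anti to the C2 aryl group, and the ligand enantiomer is chosen so that the (2R)-ketone reacts fast, giving the cis alcohol (2R,4R)-2-[3,5-bis(triisopropylsilyloxy)phenyl]-6-geranyl-5,7-bis(triisopropylsilyloxy)chroman-4-ol F2. The unreacted (2S)-ketone is separated from the more polar F2 and is 12.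

**Step 5.** Most likely to go wrong: loss of site selectivity in the etherification, with alkylation of the geranyl-flanked hydroxyl (which leads into the 8-geranyl series) or of both, because the steric and hydrogen-bond bias between the two ortho hydroxyls is modest for a reactive alkoxyphosphonium ion. Fallback, from 3 back to 9: a protecting-group relay that uses the well-documented preference for leaving the flanked hydroxyl untouched. Two equivalents of TBSCl with imidazole should silylate the two accessible hydroxyls of 3 to give 1-[4,6-bis(tert-butyldimethylsilyloxy)-3-geranyl-2-hydroxyphenyl]ethanone F3. TIPSOTf and 2,6-lutidine cap the remaining chelated hydroxyl to give 1-[4,6-bis(tert-butyldimethylsilyloxy)-3-geranyl-2-(triisopropylsilyloxy)phenyl]ethanone F4. K2CO3 in methanol at 0 °C removes the two unflanked, carbonyl-activated TBS ethers but not the flanked TIPS ether, giving 1-[3-geranyl-4,6-dihydroxy-2-(triisopropylsilyloxy)phenyl]ethanone F5. Only one ortho hydroxyl is now left and it is chelated, so TIPSCl and imidazole silylate the para hydroxyl alone to give 1-[3-geranyl-6-hydroxy-2,4-bis(triisopropylsilyloxy)phenyl]ethanone F6. Mitsunobu coupling of F6 with 7 (PPh3, DIAD, THF) then has no site choice left and gives 9.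

**Step 2.** Most likely to go wrong: erosion of site selectivity and over-silylation, because the geranyl group flanks the para hydroxyl and slows it relative to the unflanked ortho hydroxyl. Fallback, from 1 back to 4: silylate before the chain is present. With one equivalent of TIPSCl and imidazole, 1 (para hydroxyl unflanked, ortho hydroxyls equivalent) should give 1-[2,6-dihydroxy-4-(triisopropylsilyloxy)phenyl]ethanone F7. C-Geranylation of F7 with 2 (DBU, THF), in which C3 and C5 are equivalent by symmetry, gives 4.

**Step 7.** Most likely to go wrong: incomplete C-trifluoroacetylation of the enolate of the doubly ortho-substituted ketone (O-acylation or proton return), so that 9 comes back unchanged after the azide stage. Fallback, from 9 back to 11: go through the α-bromoketone. LiHMDS and TMSCl in THF at −78 °C should give the silyl enol ether {1-[2-{[3,5-bis(triisopropylsilyloxy)phenyl]methoxy}-5-geranyl-4,6-bis(triisopropylsilyloxy)phenyl]ethenyloxy}trimethylsilane F8. NBS in THF at −78 °C brominates the enol ether in preference to the chain alkenes and gives 2-bromo-1-[2-{[3,5-bis(triisopropylsilyloxy)phenyl]methoxy}-5-geranyl-4,6-bis(triisopropylsilyloxy)phenyl]ethanone F9. N,N'-Ditosylhydrazine and DBU in THF at 0 °C (N-alkylation, then loss of two sulfinate groups) convert F9 into 11.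

## Further compounds

F1 | step 8 | racemic 2-[3,5-bis(triisopropylsilyloxy)phenyl]-6-geranyl-5,7-bis(triisopropylsilyloxy)chroman-4-one | CC(C)=CCC/C(C)=C/Cc1c(O[Si](C(C)C)(C(C)C)C(C)C)cc2c(c1O[Si](C(C)C)(C(C)C)C(C)C)C(=O)CC(c1cc(O[Si](C(C)C)(C(C)C)C(C)C)cc(O[Si](C(C)C)(C(C)C)C(C)C)c1)O2
F2 | step 8 | (2R,4R)-2-[3,5-bis(triisopropylsilyloxy)phenyl]-6-geranyl-5,7-bis(triisopropylsilyloxy)chroman-4-ol | O[C@@H]1C[C@H](c2cc(O[Si](C(C)C)(C(C)C)C(C)C)cc(O[Si](C(C)C)(C(C)C)C(C)C)c2)Oc2cc(O[Si](C(C)C)(C(C)C)C(C)C)c(C/C=C(\C)CCC=C(C)C)c(O[Si](C(C)C)(C(C)C)C(C)C)c21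
F3 | step 5 | 1-[4,6-bis(tert-butyldimethylsilyloxy)-3-geranyl-2-hydroxyphenyl]ethanone | CC(=O)c1c(O[Si](C)(C)C(C)(C)C)cc(O[Si](C)(C)C(C)(C)C)c(C/C=C(\C)CCC=C(C)C)c1O
F4 | step 5 | 1-[4,6-bis(tert-butyldimethylsilyloxy)-3-geranyl-2-(triisopropylsilyloxy)phenyl]ethanone | CC(=O)c1c(O[Si](C)(C)C(C)(C)C)cc(O[Si](C)(C)C(C)(C)C)c(C/C=C(\C)CCC=C(C)C)c1O[Si](C(C)C)(C(C)C)C(C)C
F5 | step 5 | 1-[3-geranyl-4,6-dihydroxy-2-(triisopropylsilyloxy)phenyl]ethanone | CC(=O)c1c(O)cc(O)c(C/C=C(\C)CCC=C(C)C)c1O[Si](C(C)C)(C(C)C)C(C)C
F6 | step 5 | 1-[3-geranyl-6-hydroxy-2,4-bis(triisopropylsilyloxy)phenyl]ethanone | CC(=O)c1c(O)cc(O[Si](C(C)C)(C(C)C)C(C)C)c(C/C=C(\C)CCC=C(C)C)c1O[Si](C(C)C)(C(C)C)C(C)C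
F7 | step 2 | 1-[2,6-dihydroxy-4-(triisopropylsilyloxy)phenyl]ethanone | CC(=O)c1c(O)cc(O[Si](C(C)C)(C(C)C)C(C)C)cc1O
F8 | step 7 | {1-[2-{[3,5-bis(triisopropylsilyloxy)phenyl]methoxy}-5-geranyl-4,6-bis(triisopropylsilyloxy)phenyl]ethenyloxy}trimethylsilane | C=C(O[Si](C)(C)C)c1c(OCc2cc(O[Si](C(C)C)(C(C)C)C(C)C)cc(O[Si](C(C)C)(C(C)C)C(C)C)c2)cc(O[Si](C(C)C)(C(C)C)C(C)C)c(C/C=C(\C)CCC=C(C)C)c1O[Si](C(C)C)(C(C)C)C(C)C
F9 | step 7 | 2-bromo-1-[2-{[3,5-bis(triisopropylsilyloxy)phenyl]methoxy}-5-geranyl-4,6-bis(triisopropylsilyloxy)phenyl]ethanone | BrCC(=O)c1c(OCc2cc(O[Si](C(C)C)(C(C)C)C(C)C)cc(O[Si](C(C)C)(C(C)C)C(C)C)c2)cc(O[Si](C(C)C)(C(C)C)C(C)C)c(C/C=C(\C)CCC=C(C)C)c1O[Si](C(C)C)(C(C)C)C(C)C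
A1 | alternative 1 | (2S)-2-[3,5-bis(methoxymethoxy)phenyl]-6-geranyl-5,7-dihydroxychroman-4-one | CC(C)=CCC/C(C)=C/Cc1c(O)cc2c(c1O)C(=O)C[C@@H](c1cc(OCOC)cc(OCOC)c1)O2
A2 | alternative 1 | (2S)-2-[3,5-bis(methoxymethoxy)phenyl]-6-[(5-geranyl-2,2-dimethyl-4-oxo-4H-1,3-dioxin-6-yl)methyl]-2,3-dihydro-4H-pyran-4-one | CC1(C)OC(=O)C(C/C=C(\C)CCC=C(C)C)=C(CC2=CC(=O)C[C@@H](c3cc(OCOC)cc(OCOC)c3)O2)O1
A3 | alternative 2 | tert-butyl({(2S)-2-[3,5-bis(methoxymethoxy)phenyl]-6-geranyl-5,7-bis(methoxymethoxy)-2H-chromen-4-yl}oxy)dimethylsilane | CC(C)=CCC/C(C)=C/Cc1c(OCOC)cc2c(c1OCOC)C(O[Si](C)(C)C(C)(C)C)=C[C@@H](c1cc(OCOC)cc(OCOC)c1)O2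
A4 | alternative 2 | tert-butyl({1-[2-({(1S)-1-[3,5-bis(methoxymethoxy)phenyl]prop-2-en-1-yl}oxy)-5-geranyl-4,6-bis(methoxymethoxy)phenyl]ethenyl}oxy)dimethylsilane | C=C[C@@H](c1cc(OCOC)cc(OCOC)c1)Oc1cc(OCOC)c(C/C=C(\C)CCC=C(C)C)c(OCOC)c1C(=C)O[Si](C)(C)C(C)(C)C
A5 | alternative 3 | (2S,4S)-2-[3,5-bis(methoxymethoxy)phenyl]-6-geranyl-5,7-bis(methoxymethoxy)chroman-4-ol | O[C@H]1C[C@@H](c2cc(OCOC)cc(OCOC)c2)Oc2cc(OCOC)c(C/C=C(\C)CCC=C(C)C)c(OCOC)c21
A6 | alternative 3 | 2-{(1S,3S)-3-[3,5-bis(methoxymethoxy)phenyl]-1,3-dihydroxypropyl}-4-geranyl-3,5-bis(methoxymethoxy)phenyl trifluoromethanesulfonate | O[C@@H](C[C@H](O)c1cc(OCOC)cc(OCOC)c1)c1c(OS(=O)(=O)C(F)(F)F)cc(OCOC)c(C/C=C(\C)CCC=C(C)C)c1OCOC
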